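## Structural features

The target, 2-(3,5-dihydroxy-4-methoxyphenyl)-3,5-dihydroxy-7,8-dimethoxy-4H-chromen-4-one, is a flavonol: benzo ring A and pyranone ring C are fused through C4a–C8a, and ring B is attached to C2 through the single C2–C1' bond. There is no stereocentre, so the whole problem is regiochemistry among nine oxygens, of which three are methyl ethers (O7, O8, O4') and four are free hydroxyls (O3, O5, O3', O5'). Ring A is oxygenated at C5, C7 and C8 with C6 left as CH, so C6 and C8 must be told apart, and the 5,7,8-pattern must not drift to the 5,6,7-pattern, which hot strong acid brings about (Wessely–Moser rearrangement). The fragile parts are the 5,8-dioxygenated ring A (a masked quinol, easily oxidised), the 3-hydroxy enone of ring C (air-sensitive in base) and the 4'-methoxy group between two oxygens, which is the methyl ether most easily lost to Lewis acids; a route ending in a selective demethylation is therefore unattractive. The real difficulty is to put methyl groups on O7 and O8 only and to bring in the two oxygens at C3 and C8. The key step uses the fact that C2, C3, C4, C4a, C5, C6, C7, C8 and C8a form one unbranched nine-carbon chain with oxygen on C2, C4, C5, C7 and C8a, a poly-β-carbonyl chain that folds by joining C4a to C8a (ring A) and O1 to C2 (ring C). The oxygens at C3 and C8 lie off this alternating pattern: the first is carried on the chain as a benzyl ether, the second is added once ring A exists, para to the 5-hydroxyl.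

## Logic of the disconnections

15 ⇒ 14. The three O–CH2Ph bonds on O3, O3' and O5' are cut. These hydroxyls must stay unmethylated but would interfere earlier (O3 with the folding, O3' and O5' with every base step), so they travel as benzyl ethers and are released together. The 5-hydroxyl needs no mask: its hydrogen bond to the C4 carbonyl protects it, and it must be free to direct the oxidation at C8. The gain is an ending that is one neutral operation. The forward step must remove three benzyl groups without reducing C2=C3 or touching a methyl ether.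

14 ⇒ 13. The O8–CH3 bond is cut. In 13 the two phenols differ sharply, O8 being free and O5 chelated, so the methyl group can be placed without protection. The demand is monomethylation under weak base with exclusion of air, because 13 is a quinol.

13 ⇒ 11. The C8–O bond is cut. C8 carries the one ring A oxygen outside the alternating pattern of the chain, and it stands para to the 5-hydroxyl, the position a phenoxide offers to persulfate. Removing it leaves 11, whose ring A has the plain phloroglucinol pattern. The demand is para selectivity over C6 and benzyl ethers that survive aqueous alkali and the hydrolysis of an aryl sulfate.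

11 ⇒ 8. Two skeletal bonds are cut, C4a–C8a (ring A) and O1–C2 (ring C), and the C4–O–C7 unit is tied back into a 4-pyranone. This disconnection carries the plan: the nine carbons C2 to C8a become a chain kept in a storable masked form, and both rings of the chromenone arise from it in one operation. The oxygen at C7 is brought by the nucleophile that opens the pyranone; with methoxide it arrives already methylated, as 15 requires. The demand is a Claisen fold (C4a onto the ester carbon) rather than an aldol fold. The benzyloxy group on C3 is placed in 8 for that reason as well as for the C3 oxygen. The two hydroxyls that can close ring C are equivalent.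

8 ⇒ 6. The C8–C8a bond is cut, removing the carboxyl carbon of the acetate arm. What remains on the pyranone is a methyl group that can be deprotonated. The demand is that the dianion of 6 accept the electrophile at the methyl-derived carbon.

6 ⇒ 5 ⇒ 4. The C3–O bond is cut. The methylene of 4 is the most acidic position of the molecule, so nitrogen can be placed there by diazo transfer (5) and exchanged for benzyloxy by carbenoid O–H insertion. The gain is a precursor without the C3 oxygen and without a stereocentre. The demand, clean functionalisation of one methylene, is easy at this stage because the second active methylene (the acetate arm) is not yet present; this fixes the order of events.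

4 ⇒ 2 + 3. The C2–C3 bond between the aroyl carbon and a methyl carbon of the pyranone is cut. This separates ring B from the chain and leads to a symmetrical, purchasable pyranone in which either methyl group may react. The demand is monoacylation, secured because the product is held as its enolate.

2 ⇒ 1. The two benzyl ether bonds and the benzyl ester bond are cut. All three acidic groups of 1 are benzylated in one operation, and the benzyl ester serves directly as acyl donor, so no separate esterification is needed.

## Other disconnections considered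

Alternative 1: The cut runs through ring C at C2–C3 and at the C4 carbonyl. C2 comes from the nitrile oxide released from hydroximoyl chloride A1 with KHCO3; C3 and C4 come from ring A alkynylboronate A2. The (3+2) cycloaddition gives isoxazole boronate A3 with boron on the future C3. Oxidation of the C–B bond, reductive opening of the N–O bond, hydrolysis to the 2-oxygenated 1,3-diketone array, removal of the ortho benzyl group, cyclodehydration and cleavage of the 5-methyl ether would then lead to the target.
- In favour: every ring A oxygen is in place from the start, so no late oxidation at C8 is needed; on this point it is better than the chosen plan. The regiochemistry of nitrile oxide additions to alkynylboronates is dependable. The C3 oxygen is delivered by boron as cleanly as by the benzyloxy group of the chosen plan, an equal point.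
- Against: A2 requires a 1,2,3,5-tetraoxygenated benzene with one ortho oxygen differentiated, which costs several steps. Its alkyne is flanked by two ortho substituents, which should slow the cycloaddition and leave the nitrile oxide time to dimerise. The unmasking takes four or five operations. The last step is a Lewis-acid demethylation at O5 in a molecule whose 4'-methoxy group is the more labile one.
- Comparison: structurally it joins two finished arenes through ring C, whereas the chosen plan builds rings A and C from a chain. Mechanistically its key step is the more predictable. In step economy it should be the longer route by three or four steps.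

Alternative 2: The cut is the O1–C8a bond. Diketone A4, with a 2-hydroxy-4,5-dimethoxyphenyl ring, would be oxidised at a graphite anode in MeOH/LiClO4. Its 4-methoxyphenol unit becomes quinone monoketal A5, the enol oxygen on C2 adds to C8a in a conjugate sense, and loss of methanol restores the aromatic ring in flavone A6, which is the same compound as 14.
- In favour: both methyl groups on O7 and O8 are purchased in place. The closure can occur at one carbon only, as unambiguous as the symmetry-controlled closure of the chosen plan (equal). No persulfate step is needed. It should reach 14 in about half as many steps, so on step economy it is the better plan.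
- Against: closure by an enol oxygen onto a quinone monoketal is thinly precedented for chromenones. Methanol can add to the same acceptor. Three electron-rich arenes and an enolised diketone meet the anode together, so selectivity would rest on potential control. Acylated quinone monoketals are sensitive.
- Comparison: the chosen plan makes ring A, and its uncertainty is the mode of folding. This alternative buys ring A, and its uncertainty is chemoselective oxidation. The C3 benzyl ether and the final hydrogenolysis are common to both.

Alternative 3: Ring C is cut at C4a–C4, C4–C3 and O1–C2 into iodophenol A7, CO and arylalkyne A8. PdCl2(PPh3)2 under CO would give ynone A9 by carbonylative coupling, and diethylamine would close it to flavone A10.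
- In favour: it is convergent and catalytic, and forms two C–C bonds and one C–O bond in one flask. All ring A oxygens are in place with no C6/C8 question, which is better than the chosen plan. The amine-mediated closure through an enaminone is expected to favour the six-membered ring over the aurone.
- Against: the iodine of A7 lies between a hydroxyl and a methoxy group on a very electron-rich ring, so oxidative addition to zerovalent palladium and CO insertion should be slow, and coupling without CO may intrude. A7 must itself be made regioselectively. A10 has C3–H and a 5-methyl ether, so a late C3 hydroxylation and a selective 5-demethylation, with the labile 4'-methoxy group present, would remain.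
- Comparison: the step count should be about equal to the chosen plan. Its key step rests on better-charted catalysis, but its endgame is weaker than the single hydrogenolysis that ends the chosen route.

Key step: step 6

Remark on the chemistry (oxygen at C7): anhydrous methoxide opens the pyranone, so the oxygen it adds at C7 keeps its methyl group through the aromatisation of ring A. The flavone leaving step 6 is therefore formulated as the 7-methyl ether 11, not as a 5,7-diol, and no separate 7-O-methylation is planned.

Remark on the chemistry (oxygen at C3): C3 passes through the key step as a benzyloxy-bearing carbon (8; compounds 6 to 10 are racemic, and the centre becomes sp2 C3 in 11). This removes a late epoxidation of an oxidisable ring system and handicaps the aldol fold through C3.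

## Route

Step 1
Reactants: 1 3,5-dihydroxy-4-methoxybenzoic acid
Product: 2 benzyl 3,5-bis(benzyloxy)-4-methoxybenzoate
Conditions: BnBr (3.5 equiv), K2CO3 (4 equiv), DMF, 60 °C
Reagents that add atoms: benzyl bromide, BrCc1ccccc1
Why: Williamson O-alkylation; carbonate deprotonates the acid and both phenols, and all three oxygens are benzylated in one operation; the benzyl ester is an adequate acyl donor for step 2 and the 4-methoxy group is untouched.

Step 2
Reactants: 3 2,6-dimethyl-4H-pyran-4-one; 2 benzyl 3,5-bis(benzyloxy)-4-methoxybenzoate
Product: 4 2-{2-[3,5-bis(benzyloxy)-4-methoxyphenyl]-2-oxoethyl}-6-methyl-4H-pyran-4-one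
Conditions: 3 (2.2 equiv), LiN(SiMe3)2 (2.2 equiv), THF, −78 °C; then 2, −78 to −20 °C; aq NH4Cl
Reagents that add atoms: none
Why: Claisen-type C-acylation of the vinylogous enolate formed by deprotonating a methyl group of the 4-pyranone; the second equivalent of lithiated 3 turns the more acidic product into its enolate, which stops a second acylation and drives the reaction, benzyloxide being the leaving group.

Step 3
Reactants: 4 2-{2-[3,5-bis(benzyloxy)-4-methoxyphenyl]-2-oxoethyl}-6-methyl-4H-pyran-4-one
Product: 5 2-{2-[3,5-bis(benzyloxy)-4-methoxyphenyl]-1-diazo-2-oxoethyl}-6-methyl-4H-pyran-4-one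
Conditions: 4-acetamidobenzenesulfonyl azide (1.2 equiv), DBU (1.5 equiv), MeCN, 0 °C to rt
Reagents that add atoms: 4-acetamidobenzenesulfonyl azide, CC(=O)Nc1ccc(cc1)S(=O)(=O)N=[N+]=[N-]
Why: Regitz diazo transfer; the methylene of 4 lies between the aryl ketone and the vinylogous carbonyl of the pyranone and is acidic enough for DBU, whereas the 6-methyl group is far less acidic and should stay untouched.

Step 4
Reactants: 5 2-{2-[3,5-bis(benzyloxy)-4-methoxyphenyl]-1-diazo-2-oxoethyl}-6-methyl-4H-pyran-4-one
Product: 6 2-{1-(benzyloxy)-2-[3,5-bis(benzyloxy)-4-methoxyphenyl]-2-oxoethyl}-6-methyl-4H-pyran-4-one (racemic)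
Conditions: Rh2(OAc)4 (2 mol %), BnOH (5 equiv), CH2Cl2, 40 °C, slow addition of 5
Reagents that add atoms: benzyl alcohol, OCc1ccccc1
Why: Rh2(OAc)4 turns the diazo ketone into a rhodium carbenoid that inserts into the O–H bond of benzyl alcohol (carbenoid O–H insertion); the new centre forms as a racemate, which is immaterial because it becomes sp2 C3 in step 6, and the excess of alcohol should outrun attack of a pyranone carbonyl oxygen on the carbenoid.

Step 5
Reactants: 6 2-{1-(benzyloxy)-2-[3,5-bis(benzyloxy)-4-methoxyphenyl]-2-oxoethyl}-6-methyl-4H-pyran-4-one (racemic)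
Product: 8 methyl 2-(6-{1-(benzyloxy)-2-[3,5-bis(benzyloxy)-4-methoxyphenyl]-2-oxoethyl}-4-oxo-4H-pyran-2-yl)acetate (racemic), via pyranylacetic acid 7 (not isolated)
Conditions: LiN(iPr)2 (2.3 equiv), THF, −78 °C; CO2 (gas), −78 °C; cold 1 M HCl; then TMSCHN2, PhMe/MeOH, 0 °C
Reagents that add atoms: carbon dioxide, O=C=O; trimethylsilyldiazomethane, C[Si](C)(C)C=[N+]=[N-]
Why: Dianion carboxylation; the first equivalent of amide forms the stabilised benzyloxy enolate, the second deprotonates the 6-methyl group, and CO2 is taken up at this last-formed, more basic carbanion; a carboxylate is no proton source for unreacted dianion, carboxylation at the hindered enolate carbon would revert by decarboxylation on work-up, and acid 7 is esterified cold before it can lose CO2.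

Step 6
Reactants: 8 methyl 2-(6-{1-(benzyloxy)-2-[3,5-bis(benzyloxy)-4-methoxyphenyl]-2-oxoethyl}-4-oxo-4H-pyran-2-yl)acetate (racemic)
Product: 11 3-(benzyloxy)-2-[3,5-bis(benzyloxy)-4-methoxyphenyl]-5-hydroxy-7-methoxy-4H-chromen-4-one, via ring-opened enol ether 9 (not isolated), via acylphloroglucinol diketone 10 (not isolated)
Conditions: Mg(OMe)2 (8 equiv), dry degassed MeOH, 65 °C, Ar; then 2 M HCl, THF, 50 °C
Reagents that add atoms: magnesium methoxide, CO[Mg]OC
Why: Mg(OMe)2 should first form the chelated enolate of the benzyloxy ketone arm, which shuts off C4 toward nucleophiles, so methoxide adds in conjugate fashion at C7, the pyranone carbon next to the acetate arm, and the ring oxygen leaves as the C4 enolate, the reagent oxygen staying on C7 as its methyl ether in 9. In the magnesium-bound polyenolate the C4a carbon, between the C4 and C5 carbonyls, attacks the ester carbon C8a across the (E)-configured C6=C7 bond (6-exo-trig Claisen condensation), methoxide is lost and tautomerisation gives aromatic ring A of 10. On acidification one of the two ortho hydroxyls adds to the C2 ketone (6-exo-trig) and loss of water closes ring C as the 4H-chromen-4-one. The closest known reaction types are alkoxide opening of 4-pyranones to poly-β-carbonyl chains, Mg(OMe)2-mediated Claisen cyclisation of poly-β-keto esters to acylphloroglucinols, and the acid cyclodehydration of 2-hydroxyaryl 1,3-diketones that ends the Baker–Venkataraman flavone synthesis. No stereocentre is created and the racemic centre of 8 becomes sp2 C3. The selectivity needed is Claisen over aldol folding: chelation by divalent magnesium keeps the C2, C4 and C5 carbonyls enolised so that the ester is the only free electrophile, attack of C3 on C7 would create a quaternary carbon that cannot aromatise by tautomerisation and can revert, and the enol ether at C7 lowers the acidity of C8 so that C8 should not attack C4. The two hydroxyls flanking the acyl group of 10 are equivalent by symmetry, so ring C closure can give one flavone only.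

Step 7
Reactants: 11 3-(benzyloxy)-2-[3,5-bis(benzyloxy)-4-methoxyphenyl]-5-hydroxy-7-methoxy-4H-chromen-4-one
Product: 13 3-(benzyloxy)-2-[3,5-bis(benzyloxy)-4-methoxyphenyl]-5,8-dihydroxy-7-methoxy-4H-chromen-4-one, via potassium 8-sulfate 12 (not isolated)
Conditions: K2S2O8 (1.5 equiv), KOH (aq), pyridine, 15 °C; then HCl (aq), Na2SO3, 80 °C
Reagents that add atoms: potassium peroxodisulfate, [K+].[K+].[O-]S(=O)(=O)OOS(=O)(=O)[O-]
Why: Elbs persulfate oxidation; the 5-phenoxide, the only free phenol in 11, attacks peroxodisulfate through its para carbon C8 to give aryl sulfate 12, which acid hydrolyses to quinol 13; benzyl and methyl ethers are inert to cold alkaline persulfate and the reaction type is known for 3-alkoxy-5-hydroxy-7-methoxyflavones.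

Step 8
Reactants: 13 3-(benzyloxy)-2-[3,5-bis(benzyloxy)-4-methoxyphenyl]-5,8-dihydroxy-7-methoxy-4H-chromen-4-one
Product: 14 3-(benzyloxy)-2-[3,5-bis(benzyloxy)-4-methoxyphenyl]-5-hydroxy-7,8-dimethoxy-4H-chromen-4-one
Conditions: Me2SO4 (1.05 equiv), K2CO3, acetone, 56 °C, N2
Reagents that add atoms: dimethyl sulfate, COS(=O)(=O)OC
Why: Williamson methylation under weak base; the 8-hydroxyl is a free phenol whereas the 5-hydroxyl is held in a hydrogen bond to the C4 carbonyl and is much less nucleophilic, so one equivalent of dimethyl sulfate should methylate O8 only, and the inert atmosphere guards the quinol against air oxidation.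

Step 9
Reactants: 14 3-(benzyloxy)-2-[3,5-bis(benzyloxy)-4-methoxyphenyl]-5-hydroxy-7,8-dimethoxy-4H-chromen-4-one
Product: 15 2-(3,5-dihydroxy-4-methoxyphenyl)-3,5-dihydroxy-7,8-dimethoxy-4H-chromen-4-one
Conditions: H2 (1 atm), 10% Pd/C, EtOAc/MeOH, rt
Reagents that add atoms: none
Why: Catalytic hydrogenolysis of the three benzyl ethers over palladium on carbon; the tetrasubstituted C2=C3 bond of the flavonol, part of a vinylogous ester, and the aryl methyl ethers should not be reduced under one atmosphere of hydrogen at room temperature.

## Compound list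

1 | 3,5-dihydroxy-4-methoxybenzoic acid | COc1c(O)cc(C(=O)O)cc1O | starting material
2 | benzyl 3,5-bis(benzyloxy)-4-methoxybenzoate | COc1c(OCc2ccccc2)cc(C(=O)OCc2ccccc2)cc1OCc1ccccc1 | intermediate
3 | 2,6-dimethyl-4H-pyran-4-one | Cc1cc(=O)cc(C)o1 | starting material
4 | 2-{2-[3,5-bis(benzyloxy)-4-methoxyphenyl]-2-oxoethyl}-6-methyl-4H-pyran-4-one | Cc1cc(=O)cc(CC(=O)c2cc(OCc3ccccc3)c(OC)c(OCc3ccccc3)c2)o1 | intermediate
5 | 2-{2-[3,5-bis(benzyloxy)-4-methoxyphenyl]-1-diazo-2-oxoethyl}-6-methyl-4H-pyran-4-one | Cc1cc(=O)cc(C(=[N+]=[N-])C(=O)c2cc(OCc3ccccc3)c(OC)c(OCc3ccccc3)c2)o1 | intermediate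
6 | 2-{1-(benzyloxy)-2-[3,5-bis(benzyloxy)-4-methoxyphenyl]-2-oxoethyl}-6-methyl-4H-pyran-4-one (racemic) | Cc1cc(=O)cc(C(OCc2ccccc2)C(=O)c2cc(OCc3ccccc3)c(OC)c(OCc3ccccc3)c2)o1 | intermediate
7 | 2-(6-{1-(benzyloxy)-2-[3,5-bis(benzyloxy)-4-methoxyphenyl]-2-oxoethyl}-4-oxo-4H-pyran-2-yl)acetic acid (racemic) | OC(=O)Cc1cc(=O)cc(C(OCc2ccccc2)C(=O)c2cc(OCc3ccccc3)c(OC)c(OCc3ccccc3)c2)o1 | intermediate
8 | methyl 2-(6-{1-(benzyloxy)-2-[3,5-bis(benzyloxy)-4-methoxyphenyl]-2-oxoethyl}-4-oxo-4H-pyran-2-yl)acetate (racemic) | COC(=O)Cc1cc(=O)cc(C(OCc2ccccc2)C(=O)c2cc(OCc3ccccc3)c(OC)c(OCc3ccccc3)c2)o1 | intermediate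
9 | methyl (3E)-8-(benzyloxy)-9-[3,5-bis(benzyloxy)-4-methoxyphenyl]-3-methoxy-5,7,9-trioxonon-3-enoate (racemic, present as its magnesium enolate) | COC(=O)C/C(OC)=C\C(=O)CC(=O)C(OCc1ccccc1)C(=O)c1cc(OCc2ccccc2)c(OC)c(OCc2ccccc2)c1 | intermediate
10 | 2-(benzyloxy)-1-[3,5-bis(benzyloxy)-4-methoxyphenyl]-3-(2,6-dihydroxy-4-methoxyphenyl)propane-1,3-dione (racemic) | COc1cc(O)c(C(=O)C(OCc2ccccc2)C(=O)c2cc(OCc3ccccc3)c(OC)c(OCc3ccccc3)c2)c(O)c1 | intermediate
11 | 3-(benzyloxy)-2-[3,5-bis(benzyloxy)-4-methoxyphenyl]-5-hydroxy-7-methoxy-4H-chromen-4-one | COc1cc(O)c2c(=O)c(OCc3ccccc3)c(-c3cc(OCc4ccccc4)c(OC)c(OCc4ccccc4)c3)oc2c1 | intermediate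
12 | potassium 3-(benzyloxy)-2-[3,5-bis(benzyloxy)-4-methoxyphenyl]-5-hydroxy-7-methoxy-4-oxo-4H-chromen-8-yl sulfate | COc1cc(O)c2c(=O)c(OCc3ccccc3)c(-c3cc(OCc4ccccc4)c(OC)c(OCc4ccccc4)c3)oc2c1OS(=O)(=O)[O-].[K+] | intermediate
13 | 3-(benzyloxy)-2-[3,5-bis(benzyloxy)-4-methoxyphenyl]-5,8-dihydroxy-7-methoxy-4H-chromen-4-one | COc1cc(O)c2c(=O)c(OCc3ccccc3)c(-c3cc(OCc4ccccc4)c(OC)c(OCc4ccccc4)c3)oc2c1O | intermediate
14 | 3-(benzyloxy)-2-[3,5-bis(benzyloxy)-4-methoxyphenyl]-5-hydroxy-7,8-dimethoxy-4H-chromen-4-one | COc1cc(O)c2c(=O)c(OCc3ccccc3)c(-c3cc(OCc4ccccc4)c(OC)c(OCc4ccccc4)c3)oc2c1OC | intermediate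
15 | 2-(3,5-dihydroxy-4-methoxyphenyl)-3,5-dihydroxy-7,8-dimethoxy-4H-chromen-4-one | COc1cc(O)c2c(=O)c(O)c(-c3cc(O)c(OC)c(O)c3)oc2c1OC | target

## Step count and weak points

Total: 9 steps. Longest linear sequence: 9 steps (1 → 2 → 4 → 5 → 6 → 8 → 11 → 13 → 14 → 15); 3 enters at step 2.

Step 6 (key step).
- What may go wrong: misfolding of the opened chain, either by aldol closure of the C8 carbanion onto C4 or by attack of C3 on C7 followed by loss of the aroyl group. Also possible are retro-Claisen loss of the aroyl group by methoxide, failure of ring opening because the doubly deprotonated pyranone is too electron-rich, opening by adventitious hydroxide instead of methoxide, and reclosure of unreacted chain to a 4-pyranone on acidification.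
- Fallback, from 2, returning at 10: this gives up the polyketide fold and makes only ring C, by the Baker–Venkataraman logic. Ester 2 is saponified (KOH, aq THF/MeOH) to 3,5-bis(benzyloxy)-4-methoxybenzoic acid F1, which (COCl)2 and catalytic DMF convert into 3,5-bis(benzyloxy)-4-methoxybenzoyl chloride F2. Separately, purchased phloroglucinol and benzyloxyacetonitrile are joined by Hoesch acylation (ZnCl2, HCl, Et2O; then hot water) to 2-(benzyloxy)-1-(2,4,6-trihydroxyphenyl)ethan-1-one F3. Its unchelated 4-hydroxyl is methylated (Me2SO4, 1 equiv, K2CO3, acetone) to 2-(benzyloxy)-1-(2,6-dihydroxy-4-methoxyphenyl)ethan-1-one F4. Polylithiated F4 (LiN(SiMe3)2, 4 equiv, THF, −78 °C) is C-aroylated by F2 to give 10, which the acid half of step 6 closes to 11.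

Step 7 (Elbs oxidation).
- What may go wrong: low conversion, because the chelated and poorly soluble phenoxide reacts sluggishly with persulfate; competing attack at C6; further oxidation of the quinol to the 5,8-quinone.
- Fallback, from 11, returning at 14: oxidative dearomatisation with trivalent iodine replaces persulfate. PhI(OAc)2 (2.2 equiv) in MeOH at 0 °C should methoxylate the para position and oxidise once more to the quinone monoketal 3-(benzyloxy)-2-[3,5-bis(benzyloxy)-4-methoxyphenyl]-7,8,8-trimethoxy-4H-chromene-4,5(8H)-dione F5. Zn in AcOH then reduces F5 with loss of methanol to 14, so that 13 and step 8 are bypassed.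

Step 4 (O–H insertion, with the diazo transfer of step 3 behind it).
- What may go wrong: diversion of the rhodium carbenoid by attack of a pyranone carbonyl oxygen of a second molecule, by carbene dimerisation or by Wolff rearrangement; thermal 1,5-cyclisation of the vinylogous diazo ketone before use.
- Fallback, from 4, returning at 6: electrophilic oxygen transfer to the enolate replaces carbenoid chemistry. The enolate of 4 (LiN(SiMe3)2, THF, −78 °C) is hydroxylated with 2-(phenylsulfonyl)-3-phenyloxaziridine to 2-{2-[3,5-bis(benzyloxy)-4-methoxyphenyl]-1-hydroxy-2-oxoethyl}-6-methyl-4H-pyran-4-one F6. The hydroxyl is benzylated under acid catalysis (benzyl 2,2,2-trichloroacetimidate, catalytic TfOH, CH2Cl2) to give 6.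

Step 5 (dianion carboxylation).
- What may go wrong: incomplete second deprotonation of the enolate-bearing pyranone, uptake of CO2 at the wrong carbon, and decarboxylation of acid 7 before esterification.
- Fallback, from 3, returning at 8: the acetate arm is installed first, so that no free acid is handled and the electrophile met by the dianion is the robust ester 2. Monoanion carboxylation of 3 (LiN(SiMe3)2, dimethyl carbonate, THF) gives methyl 2-(6-methyl-4-oxo-4H-pyran-2-yl)acetate F7. Its dianion is acylated at the methyl-derived carbon with 2 to methyl 2-(6-{2-[3,5-bis(benzyloxy)-4-methoxyphenyl]-2-oxoethyl}-4-oxo-4H-pyran-2-yl)acetate F8. Diazo transfer at the more acidic ketone methylene gives methyl 2-(6-{2-[3,5-bis(benzyloxy)-4-methoxyphenyl]-1-diazo-2-oxoethyl}-4-oxo-4H-pyran-2-yl)acetate F9, and Rh2(OAc)4 with BnOH gives 8.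

## Further compounds

F1 | step 6 | 3,5-bis(benzyloxy)-4-methoxybenzoic acid | COc1c(OCc2ccccc2)cc(C(=O)O)cc1OCc1ccccc1
F2 | step 6 | 3,5-bis(benzyloxy)-4-methoxybenzoyl chloride | COc1c(OCc2ccccc2)cc(C(=O)Cl)cc1OCc1ccccc1
F3 | step 6 | 2-(benzyloxy)-1-(2,4,6-trihydroxyphenyl)ethan-1-one | O=C(COCc1ccccc1)c1c(O)cc(O)cc1O
F4 | step 6 | 2-(benzyloxy)-1-(2,6-dihydroxy-4-methoxyphenyl)ethan-1-one | COc1cc(O)c(C(=O)COCc2ccccc2)c(O)c1
F5 | step 7 | 3-(benzyloxy)-2-[3,5-bis(benzyloxy)-4-methoxyphenyl]-7,8,8-trimethoxy-4H-chromene-4,5(8H)-dione | COC1=CC(=O)C2=C(OC(c3cc(OCc4ccccc4)c(OC)c(OCc4ccccc4)c3)=C(OCc3ccccc3)C2=O)C1(OC)OC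
F6 | step 4 | 2-{2-[3,5-bis(benzyloxy)-4-methoxyphenyl]-1-hydroxy-2-oxoethyl}-6-methyl-4H-pyran-4-one (racemic) | Cc1cc(=O)cc(C(O)C(=O)c2cc(OCc3ccccc3)c(OC)c(OCc3ccccc3)c2)o1
F7 | step 5 | methyl 2-(6-methyl-4-oxo-4H-pyran-2-yl)acetate | COC(=O)Cc1cc(=O)cc(C)o1
F8 | step 5 | methyl 2-(6-{2-[3,5-bis(benzyloxy)-4-methoxyphenyl]-2-oxoethyl}-4-oxo-4H-pyran-2-yl)acetate | COC(=O)Cc1cc(=O)cc(CC(=O)c2cc(OCc3ccccc3)c(OC)c(OCc3ccccc3)c2)o1
F9 | step 5 | methyl 2-(6-{2-[3,5-bis(benzyloxy)-4-methoxyphenyl]-1-diazo-2-oxoethyl}-4-oxo-4H-pyran-2-yl)acetate | COC(=O)Cc1cc(=O)cc(C(=[N+]=[N-])C(=O)c2cc(OCc3ccccc3)c(OC)c(OCc3ccccc3)c2)o1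
A1 | alternative 1 | (Z)-3,5-bis(benzyloxy)-N-hydroxy-4-methoxybenzenecarboximidoyl chloride | COc1c(OCc2ccccc2)cc(/C(Cl)=N/O)cc1OCc1ccccc1
A2 | alternative 1 | 2-{[2-(benzyloxy)-3,4,6-trimethoxyphenyl]ethynyl}-4,4,5,5-tetramethyl-1,3,2-dioxaborolane | COc1cc(OC)c(C#CB2OC(C)(C)C(C)(C)O2)c(OCc2ccccc2)c1OC
A3 | alternative 1 | 5-[2-(benzyloxy)-3,4,6-trimethoxyphenyl]-3-[3,5-bis(benzyloxy)-4-methoxyphenyl]-4-(4,4,5,5-tetramethyl-1,3,2-dioxaborolan-2-yl)isoxazole | COc1cc(OC)c(-c2onc(-c3cc(OCc4ccccc4)c(OC)c(OCc4ccccc4)c3)c2B2OC(C)(C)C(C)(C)O2)c(OCc2ccccc2)c1OC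
A4 | alternative 2 | 2-(benzyloxy)-1-[3,5-bis(benzyloxy)-4-methoxyphenyl]-3-(2-hydroxy-4,5-dimethoxyphenyl)propane-1,3-dione (racemic) | COc1cc(O)c(cc1OC)C(=O)C(OCc1ccccc1)C(=O)c1cc(OCc2ccccc2)c(OC)c(OCc2ccccc2)c1
A5 | alternative 2 | 2-(benzyloxy)-1-[3,5-bis(benzyloxy)-4-methoxyphenyl]-3-(3,3,4-trimethoxy-6-oxocyclohexa-1,4-dien-1-yl)propane-1,3-dione (racemic) | COC1=CC(=O)C(=CC1(OC)OC)C(=O)C(OCc1ccccc1)C(=O)c1cc(OCc2ccccc2)c(OC)c(OCc2ccccc2)c1
A6 | alternative 2 | 3-(benzyloxy)-2-[3,5-bis(benzyloxy)-4-methoxyphenyl]-5-hydroxy-7,8-dimethoxy-4H-chromen-4-one | COc1cc(O)c2c(=O)c(OCc3ccccc3)c(-c3cc(OCc4ccccc4)c(OC)c(OCc4ccccc4)c3)oc2c1OC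
A7 | alternative 3 | 2-iodo-3,5,6-trimethoxyphenol | COc1cc(OC)c(I)c(O)c1OC
A8 | alternative 3 | 1,3-bis(benzyloxy)-5-ethynyl-2-methoxybenzene | COc1c(OCc2ccccc2)cc(C#C)cc1OCc1ccccc1
A9 | alternative 3 | 3-[3,5-bis(benzyloxy)-4-methoxyphenyl]-1-(2-hydroxy-3,4,6-trimethoxyphenyl)prop-2-yn-1-one | COc1cc(OC)c(C(=O)C#Cc2cc(OCc3ccccc3)c(OC)c(OCc3ccccc3)c2)c(O)c1OC
A10 | alternative 3 | 2-[3,5-bis(benzyloxy)-4-methoxyphenyl]-5,7,8-trimethoxy-4H-chromen-4-one | COc1cc(OC)c2c(=O)cc(-c3cc(OCc4ccccc4)c(OC)c(OCc4ccccc4)c3)oc2c1OC
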